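# Proposed total synthesis of CNP0511668.0 (23): ring D grown from a 2-pyrone

## The problem

The target 23 is a 19-membered bis(bibenzyl) in which four benzene rings are joined in a cycle by two diaryl ether oxygens (ring A to ring B, ring C to ring D) and two CH2CH2 bridges (ring B to ring C, ring D to ring A). Rings A and C are 1-alkyl-3,4-dihydroxy-5-aryloxybenzenes, ring B is a para-phenylene and ring D a meta-phenylene. There is no stereocenter and no fixed axis, so nothing has to be controlled stereochemically. The task is one of connectivity, of telling two almost identical trioxygenated rings apart, and of closing a large ring against oligomerisation. The two catechols are oxidised easily to ortho-quinones by air and base, so all four hydroxyls must stay masked until the last step and must then be freed without cleaving either diaryl ether. The two ether bonds are unequal. Ring B carries its bridge para to oxygen, so a para-formyl group can activate fluoride displacement and afterwards become the bridge. Ring D carries its bridge meta to oxygen, where no such activation exists and only a metal-mediated coupling of a hindered ortho-methoxyphenol would remain. The enabling feature is ring D itself, a benzene with four unsubstituted CH and only an oxygen and a CH2CH2 chain in a 1,3-relation. Its oxygen-bearing carbon, the CH between the substituents, the chain-bearing carbon and the first chain CH2 correspond to C-4, C-5, C-6 and the 6-methyl carbon of 4-hydroxy-6-methyl-2-pyrone 5. C-3 supplies a further ring CH, C-2 leaves as CO2, and the two missing CH come from an acetylene equivalent.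

## Retrosynthesis

**23 from 22.** The four O–CH3 bonds are cut last. Methyl ethers are chosen because phenols 1 and 7 are sold with exactly the 4,5-dimethoxy pattern required, and because they survive base, hydride, hydrogenation and prolonged heating. The forward reaction has to cleave four aryl methyl ethers while leaving both diaryl ethers intact.

**22 from 21 from 19.** The ring B–ring C bridge is cut at its central C–C bond, first as the alkene 21 and then as an ylide carbon and an aldehyde (ylide 20, generated from phosphonium salt 19). This bridge is preferred to the ring D–ring A bridge and to either ether bond as the closure site because its ring B terminus is a para-formyl group. That group also activates the ether formation one step earlier, so it serves twice. Precursor 19 is an open chain of four rings. The forward step is an intramolecular Wittig reaction at high dilution, and its alkene geometry is irrelevant because the double bond is hydrogenated.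

**19 from 18 from 16 and 17.** The bond from the ring A oxygen to the ring B carbon is cut. Fluoride displacement from 17 by the phenoxide of 16 is the obvious choice over copper chemistry because the formyl group sits para to the leaving group. The forward reaction must arylate the phenol and not the benzylic alcohol, and carbonate base secures that. The benzylic alcohol of 18 then becomes the phosphonium salt 19.

**16 from 15 from 14.** Only functional groups change: the ring C ester is the precursor of the hydroxymethyl group and the benzyl ether of the ring A phenol. Hydrogenolysis is placed before hydride reduction so that no electron-rich benzylic alcohol is ever exposed to hydrogen and palladium.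

**14 from 10 and 11.** Two C–C bonds of ring D are cut, those joining the two adjacent unsubstituted CH to their ring neighbours. This takes the ring back to the pyrone 10 and the acetylene equivalent 11. The neighbouring cut, the C–O bond between ring C and ring D, would demand an unactivated meta C–O coupling with a hindered phenol. The chosen cut instead moves that ether bond to C-4 of a pyrone, where it is a vinylogous ester made by addition–elimination. The forward reaction must turn a donor-substituted pyrone into a benzene by cycloaddition, loss of CO2 and loss of the sulfinyl group. It needs no regiocontrol.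

**10 from 8 and 4.** The CH2–CH2 bond of the ring D–ring A bridge is cut between the pyrone 6-methyl carbon (as its anion 9) and the benzylic carbon of bromide 4. The methyl group of 8 is the only position that gives an extended dienolate, so the bridge is formed by a simple alkylation and no stilbene or reduction is needed here. The base must deprotonate without attacking the ester or displacing the aryloxy group.

**8 from 6 and 7, and 6 from 5.** The bond from the ring C oxygen to pyrone C-4 is cut. Bromide 6 is a vinylogous acyl bromide and takes the phenoxide of 7 by addition–elimination under mild carbonate conditions. It comes in one step from the commodity pyrone 5.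

**4 from 3 from 2 from 1.** Bromide 4 arises from the commercial aldehyde 1 by benzylation, reduction and bromination. The benzyl group marks the one oxygen of ring A that will later carry ring B.

## Roads not taken

**Alternative 1:** The cut removes the two outer C–O bonds of rings A and C. In the forward direction the bis(di-tert-butylsilanol) ether A2 of the macrocycle lacking these two hydroxyls would be oxidised with Pd(OPiv)2 (divalent palladium) and PhI(OAc)2 at the free ortho C–H of each ring. This would give the bis(silylene) acetal A1.
- Merits: the catechols emerge already protected, and fluoride releases them far more gently than a Lewis acid cleaves methyl ethers. In this respect the road is better than the chosen one.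
- Weak points: two C–H oxidations must both go to completion on the most valuable intermediate. A hypervalent iodine oxidant meets two electron-rich diaryl ethers and four benzylic CH2 groups. The bulky silanol has to be installed on phenols flanked by an aryloxy group. The meta ether of ring D is not addressed at all and would still need a copper coupling.
- Comparison: the chosen plan accepts one harsh final demethylation. Against the gentler endgame of A1 it sets an oxygenation pattern that is bought with 1 and 7, and an uncertain step (step 7) that falls mid-route on an acyclic intermediate.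

**Alternative 2:** The cut is the bond from the ring A oxygen to ring B, made as the ring-closing event. The phenoxide of the seco compound A4, which carries a 4-fluoro-3-nitrophenyl ring B, would displace fluoride under K2CO3 in DMF to give the nitro macrocycle A3.
- Merits: nitro-activated macroetherification is among the most dependable large-ring closures and tolerates only moderate dilution. As a ring closure it is probably more reliable than the Wittig closure of 19, and this is conceded.
- Weak points: the nitro group is extraneous and must be removed by reduction, diazotisation and hydrodediazoniation. On a polyether with electron-rich rings this invites azo coupling and adds three operations. Ring D again needs a separate solution.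
- Comparison: the chosen plan closes and saturates the ring in two steps and leaves nothing to erase. It also makes ring D, which this road does not. The cost is a high-dilution olefination whose outcome is less certain.

**Alternative 3:** The cut removes the central C–O bonds of rings A and C from a resorcinol-type macrocycle. The bis(MOM ether) A6 would be lithiated twice with sec-BuLi and TMEDA between the two oxygens of each ring, trapped with B(OMe)3 and oxidised with H2O2 to give the diol A5.
- Merits: the site between two oxygen substituents is the most acidic aryl C–H, so the regiochemistry argument is sound. Resorcinol building blocks are cheap and the final MOM removal is mild.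
- Weak points: a dianion must be formed on a macrocycle that offers four bibenzylic CH2 groups and further positions ortho to a single oxygen on all four rings. Incomplete dilithiation gives mixtures of mono- and dihydroxylated material. The step is cryogenic, sits at the end of the route, and again does not solve the ring D ether.
- Comparison: the chosen plan does no late C–H functionalisation, and its ring D construction is independent of how the catechols are installed. It gives up the milder final deprotection of A5.

Key step: step 7

Assumption: alkene 21 is carried forward as an E/Z mixture because both isomers give the same bibenzyl 22; the transient adducts 12 and 13 are racemic diastereomer mixtures whose stereocenters are destroyed in the same flask.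

## Route

Step 1
Reactants: 1 3-hydroxy-4,5-dimethoxybenzaldehyde
Product: 2 3-(benzyloxy)-4,5-dimethoxybenzaldehyde
Conditions: BnBr, K2CO3, DMF, rt
Reagents that add atoms: benzyl bromide, BrCc1ccccc1
Why: Williamson ether synthesis on the only phenol; the benzyl group marks the oxygen that will later carry ring B and is stable to all steps up to step 8.

Step 2
Reactants: 2 3-(benzyloxy)-4,5-dimethoxybenzaldehyde
Product: 3 [3-(benzyloxy)-4,5-dimethoxyphenyl]methanol
Conditions: NaBH4, MeOH, 0 °C
Reagents that add atoms: none
Why: Borohydride reduction of an aryl aldehyde; no other reducible group is present.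

Step 3
Reactants: 3 [3-(benzyloxy)-4,5-dimethoxyphenyl]methanol
Product: 4 1-(benzyloxy)-5-(bromomethyl)-2,3-dimethoxybenzene
Conditions: PBr3, CH2Cl2, 0 °C
Reagents that add atoms: phosphorus tribromide, BrP(Br)Br
Why: Standard conversion of a benzylic alcohol into the bromide; the electron-rich bromide should be used without long storage.

Step 4
Reactants: 5 4-hydroxy-6-methyl-2H-pyran-2-one
Product: 6 4-bromo-6-methyl-2H-pyran-2-one
Conditions: Bu4NBr, P2O5, toluene, 100 °C
Reagents that add atoms: tetrabutylammonium bromide, [Br-].CCCC[N+](CCCC)(CCCC)CCCC
Why: Activation of the vinylogous acid as a phosphate and addition–elimination by bromide, the established preparation of this bromopyrone.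

Step 5
Reactants: 6 4-bromo-6-methyl-2H-pyran-2-one; 7 methyl 3-hydroxy-4,5-dimethoxybenzoate
Product: 8 methyl 3,4-dimethoxy-5-[(6-methyl-2-oxo-2H-pyran-4-yl)oxy]benzoate
Conditions: K2CO3, DMF, rt to 50 °C
Reagents that add atoms: none
Why: Addition–elimination of the phenoxide at C-4 of a vinylogous acyl bromide; this forms the future ring C–ring D ether without any arene C–O coupling.

Step 6
Reactants: 8 methyl 3,4-dimethoxy-5-[(6-methyl-2-oxo-2H-pyran-4-yl)oxy]benzoate; 4 1-(benzyloxy)-5-(bromomethyl)-2,3-dimethoxybenzene
Product: 10 methyl 3-[(6-{2-[3-(benzyloxy)-4,5-dimethoxyphenyl]ethyl}-2-oxo-2H-pyran-4-yl)oxy]-4,5-dimethoxybenzoate, via lithiated pyrone 9 (not isolated)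
Conditions: LiN(iPr)2, THF–DMPU, −78 °C; then 4, −78 to −40 °C
Reagents that add atoms: none
Why: Vinylogous deprotonation of the 6-methyl group gives the extended lithium dienolate 9, which is alkylated at the exocyclic carbon by the benzylic bromide (SN2); this lateral alkylation is established for 4-alkoxy-6-methyl-2-pyrones, and the hindered amide at −78 °C should spare the methyl benzoate and the C-4 aryloxy group.

Step 7
Reactants: 10 methyl 3-[(6-{2-[3-(benzyloxy)-4,5-dimethoxyphenyl]ethyl}-2-oxo-2H-pyran-4-yl)oxy]-4,5-dimethoxybenzoate; 11 phenyl vinyl sulfoxide (racemic)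
Product: 14 methyl 3-(3-{2-[3-(benzyloxy)-4,5-dimethoxyphenyl]ethyl}phenoxy)-4,5-dimethoxybenzoate, via bridged lactone adduct 12 (not isolated), via cyclohexadienyl sulfoxide 13 (not isolated)
Conditions: 11 (10 equiv), BHT (cat.), 1,2-dichlorobenzene, 150 °C, sealed tube
Reagents that add atoms: none
Why: This is the known benzannulation of 2-pyrones, a Diels–Alder reaction with an acetylene equivalent followed by cycloreversion. Pyrone 10 acts as the diene across C-3 and C-6 and adds 11 in a thermal suprafacial [4+2] cycloaddition; this closes the six-membered carbocycle that becomes ring D and forms both new C–C bonds in one intermolecular event, giving the bridged lactone 12. Retro-[4+2] loss of CO2 from 12 gives the cyclohexa-1,3-diene 13, whose sulfinyl-bearing carbon has only one hydrogen-bearing neighbour, the CH2 group, so the thermal syn elimination of benzenesulfenic acid can only lead to the arene 14. The stereocenters of 12 and 13 (bridgeheads, sulfinyl carbon, sulfur) are transient and are all erased on aromatisation, so neither endo/exo nor facial selectivity matters. Regioselectivity is not needed either: the nucleophilic C-3 should bond to the unsubstituted terminus of 11, but the opposite orientation gives the same arene because both dienophile carbons end as unsubstituted ring CH. What the step needs is rate, since a 4-aryloxy-6-alkyl-2-pyrone is a partly aromatic, donor-substituted diene; its two oxygen donors raise the HOMO towards the electron-poor alkene, and a large excess of 11 at high concentration, the gain of a benzene ring and the loss of a gas should carry the sequence through. Ester, benzyl ether and methyl ethers are inert to neutral heating.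

Step 8
Reactants: 14 methyl 3-(3-{2-[3-(benzyloxy)-4,5-dimethoxyphenyl]ethyl}phenoxy)-4,5-dimethoxybenzoate
Product: 15 methyl 3-{3-[2-(3-hydroxy-4,5-dimethoxyphenyl)ethyl]phenoxy}-4,5-dimethoxybenzoate
Conditions: H2 (1 atm), Pd/C, EtOAc–MeOH, rt
Reagents that add atoms: none
Why: Hydrogenolysis of the benzyl aryl ether; it is run at the ester stage so that no benzylic alcohol is present to be over-reduced, and after chromatography of 14 to remove sulfur residues.

Step 9
Reactants: 15 methyl 3-{3-[2-(3-hydroxy-4,5-dimethoxyphenyl)ethyl]phenoxy}-4,5-dimethoxybenzoate
Product: 16 5-(2-{3-[5-(hydroxymethyl)-2,3-dimethoxyphenoxy]phenyl}ethyl)-2,3-dimethoxyphenol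
Conditions: LiAlH4 (excess), THF, 0 °C to rt; dilute HCl work-up
Reagents that add atoms: none
Why: Hydride reduction of the methyl ester to the benzylic alcohol; the phenol is merely deprotonated and is recovered on acidic work-up.

Step 10
Reactants: 16 5-(2-{3-[5-(hydroxymethyl)-2,3-dimethoxyphenoxy]phenyl}ethyl)-2,3-dimethoxyphenol; 17 4-fluorobenzaldehyde
Product: 18 4-[5-(2-{3-[5-(hydroxymethyl)-2,3-dimethoxyphenoxy]phenyl}ethyl)-2,3-dimethoxyphenoxy]benzaldehyde
Conditions: K2CO3, DMF, 130 °C
Reagents that add atoms: none
Why: Nucleophilic aromatic substitution of fluoride activated by the para-formyl group; carbonate ionises only the phenol, so the benzylic alcohol should remain unarylated.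

Step 11
Reactants: 18 4-[5-(2-{3-[5-(hydroxymethyl)-2,3-dimethoxyphenoxy]phenyl}ethyl)-2,3-dimethoxyphenoxy]benzaldehyde
Product: 19 {3-[3-(2-{3-(4-formylphenoxy)-4,5-dimethoxyphenyl}ethyl)phenoxy]-4,5-dimethoxybenzyl}triphenylphosphonium bromide
Conditions: PPh3·HBr, MeCN, reflux
Reagents that add atoms: triphenylphosphine hydrobromide, Br.c1ccc(cc1)P(c1ccccc1)c1ccccc1
Why: The para-methoxy-stabilised benzylic alcohol is ionised by HBr and captured by PPh3 to give the phosphonium salt in one operation; aryl aldehydes tolerate these conditions, as in the standard preparation of formyl phosphonium salts for bis(bibenzyl) macrocycles.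

Step 12
Reactants: 19 {3-[3-(2-{3-(4-formylphenoxy)-4,5-dimethoxyphenyl}ethyl)phenoxy]-4,5-dimethoxybenzyl}triphenylphosphonium bromide
Product: 21 macrocyclic stilbene, the tetramethyl ether of 23 with CH=CH in place of the ring B–ring C bridge (E/Z mixture), via phosphonium ylide 20 (not isolated)
Conditions: NaOMe, CH2Cl2, rt, slow addition of 19 (final concentration about 1 mM)
Reagents that add atoms: none
Why: Intramolecular Wittig reaction of a semi-stabilised benzylic ylide with the aryl aldehyde under high dilution, the classical closure of marchantin-type macrocycles; alkene geometry is irrelevant.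

Step 13
Reactants: 21 macrocyclic stilbene (E/Z mixture)
Product: 22 tetra-O-methyl ether of 23 (19-membered macrocycle with two CH2CH2 bridges)
Conditions: H2 (1 atm), Pd/C, EtOAc, rt
Reagents that add atoms: none
Why: Catalytic hydrogenation of the stilbene double bond; both geometric isomers converge on one bibenzyl, and diaryl ethers and methyl ethers are inert.

Step 14
Reactants: 22 tetra-O-methyl ether of 23
Product: 23 CNP0511668.0, the 19-membered bis(bibenzyl) with 3,4-dihydroxy groups on rings A and C
Conditions: BBr3, CH2Cl2, −78 °C to rt; then MeOH, H2O, under argon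
Reagents that add atoms: none
Why: Lewis-acid cleavage of the four aryl methyl ethers by bromide attack at methyl; diaryl ethers are not cleaved under these conditions, and work-up under inert gas protects the catechols from air oxidation.

## Compound list

1 | 3-hydroxy-4,5-dimethoxybenzaldehyde | O=Cc1cc(O)c(OC)c(OC)c1 | starting material
2 | 3-(benzyloxy)-4,5-dimethoxybenzaldehyde | O=Cc1cc(OCc2ccccc2)c(OC)c(OC)c1 | intermediate
3 | [3-(benzyloxy)-4,5-dimethoxyphenyl]methanol | OCc1cc(OCc2ccccc2)c(OC)c(OC)c1 | intermediate
4 | 1-(benzyloxy)-5-(bromomethyl)-2,3-dimethoxybenzene | BrCc1cc(OCc2ccccc2)c(OC)c(OC)c1 | intermediate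
5 | 4-hydroxy-6-methyl-2H-pyran-2-one | CC1=CC(O)=CC(=O)O1 | starting material
6 | 4-bromo-6-methyl-2H-pyran-2-one | CC1=CC(Br)=CC(=O)O1 | intermediate
7 | methyl 3-hydroxy-4,5-dimethoxybenzoate | COC(=O)c1cc(O)c(OC)c(OC)c1 | starting material
8 | methyl 3,4-dimethoxy-5-[(6-methyl-2-oxo-2H-pyran-4-yl)oxy]benzoate | COC(=O)c1cc(OC)c(OC)c(c1)OC1=CC(=O)OC(C)=C1 | intermediate
9 | lithiated pyrone, the 6-(lithiomethyl) dienolate of 8 | [Li]CC1=CC(Oc2cc(cc(OC)c2OC)C(=O)OC)=CC(=O)O1 | intermediate (not isolated)
10 | methyl 3-[(6-{2-[3-(benzyloxy)-4,5-dimethoxyphenyl]ethyl}-2-oxo-2H-pyran-4-yl)oxy]-4,5-dimethoxybenzoate | O=C1C=C(Oc2cc(cc(OC)c2OC)C(=O)OC)C=C(CCc2cc(OC)c(OC)c(OCc3ccccc3)c2)O1 | intermediate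
11 | phenyl vinyl sulfoxide (racemic at sulfur) | C=CS(=O)c1ccccc1 | starting material
12 | bridged lactone adduct, methyl 3-({1-[2-(3-(benzyloxy)-4,5-dimethoxyphenyl)ethyl]-3-oxo-7-(phenylsulfinyl)-2-oxabicyclo[2.2.2]oct-5-en-5-yl}oxy)-4,5-dimethoxybenzoate (racemic diastereomer mixture, expected regioisomer drawn) | O=C1OC2(CCc3cc(OC)c(OC)c(OCc4ccccc4)c3)C=C(Oc3cc(cc(OC)c3OC)C(=O)OC)C1CC2S(=O)c1ccccc1 | intermediate (not isolated)
13 | cyclohexadienyl sulfoxide, methyl 3-[(5-{2-[3-(benzyloxy)-4,5-dimethoxyphenyl]ethyl}-4-(phenylsulfinyl)cyclohexa-1,5-dien-1-yl)oxy]-4,5-dimethoxybenzoate (racemic diastereomer mixture) | O=S(c1ccccc1)C1CC=C(Oc2cc(cc(OC)c2OC)C(=O)OC)C=C1CCc1cc(OC)c(OC)c(OCc2ccccc2)c1 | intermediate (not isolated)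
14 | methyl 3-(3-{2-[3-(benzyloxy)-4,5-dimethoxyphenyl]ethyl}phenoxy)-4,5-dimethoxybenzoate | COC(=O)c1cc(OC)c(OC)c(c1)Oc1cccc(c1)CCc1cc(OC)c(OC)c(OCc2ccccc2)c1 | intermediate
15 | methyl 3-{3-[2-(3-hydroxy-4,5-dimethoxyphenyl)ethyl]phenoxy}-4,5-dimethoxybenzoate | COC(=O)c1cc(OC)c(OC)c(c1)Oc1cccc(c1)CCc1cc(OC)c(OC)c(O)c1 | intermediate
16 | 5-(2-{3-[5-(hydroxymethyl)-2,3-dimethoxyphenoxy]phenyl}ethyl)-2,3-dimethoxyphenol | OCc1cc(OC)c(OC)c(c1)Oc1cccc(c1)CCc1cc(OC)c(OC)c(O)c1 | intermediate
17 | 4-fluorobenzaldehyde | O=Cc1ccc(F)cc1 | starting material
18 | 4-[5-(2-{3-[5-(hydroxymethyl)-2,3-dimethoxyphenoxy]phenyl}ethyl)-2,3-dimethoxyphenoxy]benzaldehyde | OCc1cc(OC)c(OC)c(c1)Oc1cccc(c1)CCc1cc(OC)c(OC)c(Oc2ccc(C=O)cc2)c1 | intermediate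
19 | {3-[3-(2-{3-(4-formylphenoxy)-4,5-dimethoxyphenyl}ethyl)phenoxy]-4,5-dimethoxybenzyl}triphenylphosphonium bromide | [Br-].COc1cc(C[P+](c2ccccc2)(c2ccccc2)c2ccccc2)cc(Oc2cccc(CCc3cc(OC)c(OC)c(Oc4ccc(C=O)cc4)c3)c2)c1OC | intermediate
20 | phosphonium ylide derived from 19 | COc1cc(C=P(c2ccccc2)(c2ccccc2)c2ccccc2)cc(Oc2cccc(CCc3cc(OC)c(OC)c(Oc4ccc(C=O)cc4)c3)c2)c1OC | intermediate (not isolated)
21 | macrocyclic stilbene, tetramethyl ether of 23 with CH=CH between rings B and C (E/Z mixture, drawn without alkene descriptor) | COc1cc2cc(c1OC)Oc1ccc(cc1)C=Cc1cc(OC)c(OC)c(c1)Oc1cccc(c1)CC2 | intermediate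
22 | tetra-O-methyl ether of 23 | COc1cc2cc(c1OC)Oc1ccc(cc1)CCc1cc(OC)c(OC)c(c1)Oc1cccc(c1)CC2 | intermediate
23 | CNP0511668.0 (no stereocenters) | Oc1cc2cc(c1O)Oc1ccc(cc1)CCc1cc(O)c(O)c(c1)Oc1cccc(c1)CC2 | target

## Step count and risks

Total: 14 steps. Longest linear sequence: 12 steps (steps 1–3 and 6–14 from aldehyde 1); the pyrone branch (steps 4 and 5) joins at step 6.

**Step 7 (key step).** The cycloaddition may be too slow for the donor-substituted pyrone, so that the vinyl sulfoxide is consumed by self-condensation of released sulfenic acid and by polymerisation before it adds. Sulfenylation of the electron-rich rings by those sulfur by-products is a second hazard. The fallback abandons the pyrone and makes the ring C–ring D ether by copper coupling; it sets out from aldehyde 2 and phenol 7 and returns at 14. Horner–Wadsworth–Emmons olefination of 2 with diethyl (3-bromobenzyl)phosphonate (NaH, THF) should give the E-stilbene 1-(benzyloxy)-5-[(E)-2-(3-bromophenyl)ethenyl]-2,3-dimethoxybenzene F1. Diimide reduction (TsNHNH2, NaOAc, THF–H2O, reflux), which spares the benzyl ether and the aryl bromide, should give the bibenzyl bromide 1-(benzyloxy)-5-[2-(3-bromophenyl)ethyl]-2,3-dimethoxybenzene F2. Ullmann ether coupling of F2 with 7 (CuI, N,N-dimethylglycine, Cs2CO3, dioxane, 100 °C) should then give 14. This is the hindered meta C–O coupling the main plan avoids, which is why it is held in reserve.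

**Step 6.** Deprotonation may occur at C-3 in place of the methyl group, the amide or the dienolate may attack C-4 with loss of aryloxide, or the product may be alkylated a second time. The fallback changes the order of events so that the alkylation is done before the aryloxy group and the ester are present; it sets out from pyrone 5 and bromide 4 and returns at 10. The dianion of 5 (2 equiv LiN(iPr)2, THF–DMPU, −78 °C) is alkylated at the 6-methyl carbon by 4 to give 6-{2-[3-(benzyloxy)-4,5-dimethoxyphenyl]ethyl}-4-hydroxy-2H-pyran-2-one F3. Bromination with PBr3 in DMF gives the 4-bromopyrone F4, and displacement by the phenoxide of 7 (K2CO3, DMF) gives 10.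

**Step 12.** Intermolecular olefination may outrun ring closure and give dimers and oligomers, since the 19-membered transition state is entropically costly. The fallback replaces olefination by reductive carbonyl coupling; it sets out from 18 and returns at 21. Oxidation of the benzylic alcohol of 18 with MnO2 in CH2Cl2 gives the dialdehyde 3-{3-[2-(3-(4-formylphenoxy)-4,5-dimethoxyphenyl)ethyl]phenoxy}-4,5-dimethoxybenzaldehyde F5. McMurry coupling with low-valent titanium from TiCl4 and Zn in refluxing THF under high dilution gives 21.

**Step 10.** Displacement of fluoride by the hindered ortho-methoxy phenoxide may be slow enough at 130 °C that arylation of the benzylic alcohol or base-induced degradation of the aldehyde competes. The fallback forms the same bond by oxidative copper coupling at room temperature; it sets out from 16 and returns at 18. Chan–Lam arylation of 16 with 4-formylphenylboronic acid (Cu(OAc)2, pyridine, 4 Å molecular sieves, CH2Cl2, air) gives 18 directly and creates no new intermediate.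

## Further compounds

F1 | step 7 | 1-(benzyloxy)-5-[(E)-2-(3-bromophenyl)ethenyl]-2,3-dimethoxybenzene | Brc1cccc(c1)/C=C/c1cc(OC)c(OC)c(OCc2ccccc2)c1
F2 | step 7 | 1-(benzyloxy)-5-[2-(3-bromophenyl)ethyl]-2,3-dimethoxybenzene | Brc1cccc(c1)CCc1cc(OC)c(OC)c(OCc2ccccc2)c1
F3 | step 6 | 6-{2-[3-(benzyloxy)-4,5-dimethoxyphenyl]ethyl}-4-hydroxy-2H-pyran-2-one | OC1=CC(=O)OC(CCc2cc(OC)c(OC)c(OCc3ccccc3)c2)=C1
F4 | step 6 | 6-{2-[3-(benzyloxy)-4,5-dimethoxyphenyl]ethyl}-4-bromo-2H-pyran-2-one | BrC1=CC(=O)OC(CCc2cc(OC)c(OC)c(OCc3ccccc3)c2)=C1
F5 | step 12 | 3-{3-[2-(3-(4-formylphenoxy)-4,5-dimethoxyphenyl)ethyl]phenoxy}-4,5-dimethoxybenzaldehyde | O=Cc1ccc(cc1)Oc1cc(CCc2cccc(c2)Oc2cc(C=O)cc(OC)c2OC)cc(OC)c1OC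
F0 | step 10 | none | none
A1 | alternative 1 | macrocycle with both catechols as di-tert-butylsilylene acetals | CC(C)(C)[Si]1(C(C)(C)C)Oc2cc3cc(c2O1)Oc1ccc(cc1)CCc1cc2O[Si](C(C)(C)C)(C(C)(C)C)Oc2c(c1)Oc1cccc(c1)CC3
A2 | alternative 1 | bis(di-tert-butylsilanol) ether of the macrocycle lacking the two outer hydroxyls | CC(C)(C)[Si](O)(C(C)(C)C)Oc1ccc2cc1Oc1ccc(cc1)CCc1ccc(O[Si](O)(C(C)(C)C)C(C)(C)C)c(c1)Oc1cccc(c1)CC2
A3 | alternative 2 | tetramethyl ether macrocycle with a nitro group on ring B ortho to the ether | COc1cc2cc(c1OC)Oc1ccc(cc1[N+](=O)[O-])CCc1cc(OC)c(OC)c(c1)Oc1cccc(c1)CC2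
A4 | alternative 2 | seco phenol carrying a 4-fluoro-3-nitrophenyl ring B | Oc1cc(CCc2cccc(c2)Oc2cc(CCc3ccc(F)c(c3)[N+](=O)[O-])cc(OC)c2OC)cc(OC)c1OC
A5 | alternative 3 | macrocycle with both central hydroxyls free and the outer hydroxyls as MOM ethers | COCOc1cc2cc(c1O)Oc1ccc(cc1)CCc1cc(OCOC)c(O)c(c1)Oc1cccc(c1)CC2
A6 | alternative 3 | bis(MOM ether) macrocycle lacking the two central hydroxyls | COCOc1cc2cc(c1)Oc1ccc(cc1)CCc1cc(OCOC)cc(c1)Oc1cccc(c1)CC2
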